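## Retrosynthetic overview
1. The O–C3 enol-ether bond of the furanone is made last, by transannular attack of O10 on a 10-membered 2-yn-1-one. This C–O closure is the key step.
2. The C8 ester comes from acylation of a free 8β-OH. The γ-lactone C12–O6 bond and the C6–C7 bond come from one Cr(II) ring closure of a (Z)-enal onto a vinyl epoxide.
3. The C8–O bond and its configuration come from a chlorohydrin-to-epoxide closure with inversion, starting from an organocatalytic α-chloro aldehyde.
4. The C1–C2 bond comes from the acetylide of (Z)-3-methylpent-2-en-4-yn-1-ol (C2–C6, C15) adding to a C1 aldehyde. Carbons C1, C7–C10 and C14 come from (R)-linalool by double ozonolysis.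
5. Ring order: temporary oxirane, then the 10-membered carbocycle and γ-lactone in one operation, then the 3(2H)-furanone.

Assumption: locants C1–C15 follow germacrane numbering of the target; commercial (R)-(−)-linalool of ≥95 % ee is used; the (2R,5R) catalyst in step 3 is taken to be the enantiomer that gives (S)-2-chloroaldehydes (otherwise its mirror image is used).

## Route

Step 1
Reactants: 1 (R)-(−)-linalool
Product: 2 (3R)-3,7-dimethyl-3-(triethylsilyloxy)octa-1,6-diene
Conditions: TESOTf, 2,6-lutidine, CH2Cl2, −78 → 0 °C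
Reagents that add atoms: triethylsilyl trifluoromethanesulfonate, CC[Si](CC)(CC)OS(=O)(=O)C(F)(F)F
Why: O-silylation of a hindered tertiary alcohol with a silyl triflate under buffered conditions; the chiral-pool C10 centre (R) is untouched, and the ether later stops O10 from adding to aldehydes or opening the epoxide.

Step 2
Reactants: 2 (3R)-3,7-dimethyl-3-(triethylsilyloxy)octa-1,6-diene
Product: 3 (2R)-2-methyl-2-(triethylsilyloxy)pentanedial
Conditions: O3, CH2Cl2, −78 °C; Me2S, −78 °C → rt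
Reagents that add atoms: ozone, [O-][O+]=O
Why: Exhaustive ozonolysis with reductive work-up cuts both alkenes at once and gives a dialdehyde with very different ends (C7 unhindered and enolisable, C1 neopentyl-type with no α-H); C10 is untouched.

Step 3
Reactants: 3 (2R)-2-methyl-2-(triethylsilyloxy)pentanedial
Product: 4 (2R,4S)-4-chloro-2-methyl-2-(triethylsilyloxy)pentanedial
Conditions: NCS (1.1 equiv), (2R,5R)-2,5-diphenylpyrrolidine (10 mol %), CH2Cl2, 0 °C; used without chromatography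
Reagents that add atoms: N-chlorosuccinimide, O=C1CCC(=O)N1Cl
Why: Enamine-catalysed asymmetric α-chlorination of an aldehyde; only the C7 aldehyde can form an enamine, so chlorine enters at C8 alone, and the C2-symmetric catalyst sets 8S independently of the remote C10 centre.

Step 4
Reactants: 4 (2R,4S)-4-chloro-2-methyl-2-(triethylsilyloxy)pentanedial
Product: 5 methyl (3R,4S,6R)-4-chloro-3-hydroxy-6-methyl-2-methylidene-7-oxo-6-(triethylsilyloxy)heptanoate
Conditions: DIBAL-H, NMO, methyl propiolate, THF, 0 °C (pre-formed vinylalane, 1.05 equiv); then 4, −40 → 0 °C; aq. Rochelle salt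
Reagents that add atoms: methyl propiolate, C#CC(=O)OC
Why: Vinylalumination, a non-basic Morita–Baylis–Hillman equivalent; the bulky α-aluminated acrylate adds only to the activated, unhindered α-chloro aldehyde without epimerising C8, and Cornforth–Evans control gives mainly the anti (7R) chlorohydrin, whose C7 centre is erased in step 8.

Step 5
Reactants: 5 methyl (3R,4S,6R)-4-chloro-3-hydroxy-6-methyl-2-methylidene-7-oxo-6-(triethylsilyloxy)heptanoate
Product: 6 methyl 2-[(2R,3R)-3-[(2R)-2-methyl-3-oxo-2-(triethylsilyloxy)propyl]oxiran-2-yl]prop-2-enoate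
Conditions: Cs2CO3, MeCN, 0 °C → rt
Reagents that add atoms: none
Why: Intramolecular Williamson-type 3-exo-tet closure of a chlorohydrin; the C7 alkoxide displaces chloride with clean inversion, so 8S C–Cl becomes the 8R C–O bond of the target, and the vinyl epoxide masks both the 8-OH and the future C7 nucleophile without a protecting group.

Step 6
Reactants: 6 methyl 2-[(2R,3R)-3-[(2R)-2-methyl-3-oxo-2-(triethylsilyloxy)propyl]oxiran-2-yl]prop-2-enoate; 7 (Z)-3-methylpent-2-en-4-yn-1-ol
Product: 10 methyl 2-[(2R,3R)-3-[(2R,6Z)-2,6-dimethyl-2,3,8-tris(triethylsilyloxy)oct-6-en-4-yn-1-yl]oxiran-2-yl]prop-2-enoate (C1 epimers), via dilithiated enynol 8 (not isolated), via dilithium dialkoxide adduct 9 (not isolated)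
Conditions: 7, n-BuLi (2 equiv per 7), THF, −78 → −20 °C; 6, −78 °C; TESCl, DMAP (cat.), −78 → 0 °C
Reagents that add atoms: chlorotriethylsilane, CC[Si](Cl)(CC)CC
Why: 1,2-addition of a lithium acetylide to a non-enolisable aldehyde (ester, acrylate and epoxide are inert at −78 °C), followed by in-situ O-silylation that stops O1 from opening the epoxide; the C1 carbinol forms as a mixture and is erased in step 10, and the 4Z alkene is carried unchanged from 7.

Step 7
Reactants: 10 methyl 2-[(2R,3R)-3-[(2R,6Z)-2,6-dimethyl-2,3,8-tris(triethylsilyloxy)oct-6-en-4-yn-1-yl]oxiran-2-yl]prop-2-enoate (C1 epimers)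
Product: 11 methyl 2-[(2R,3R)-3-[(2R,6Z)-2,6-dimethyl-8-oxo-2,3-bis(triethylsilyloxy)oct-6-en-4-yn-1-yl]oxiran-2-yl]prop-2-enoate (C1 epimers)
Conditions: (COCl)2, DMSO, CH2Cl2, −78 → −40 °C; Et3N, −78 → −20 °C
Reagents that add atoms: none
Why: Swern oxidation applied directly to silyl ethers; only the primary TES ether is exchanged and oxidised while the secondary and tertiary TES ethers survive, no stereocentre is formed, and the low temperature keeps the enal Z.

Step 8
Reactants: 11 methyl 2-[(2R,3R)-3-[(2R,6Z)-2,6-dimethyl-8-oxo-2,3-bis(triethylsilyloxy)oct-6-en-4-yn-1-yl]oxiran-2-yl]prop-2-enoate (C1 epimers)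
Product: 15 (4Z,6R,7R,8R,10R)-8-hydroxy-1,10-bis(triethylsilyloxy)germacra-4,11(13)-dien-2-yn-12,6-olide (C1 epimers), via allylic iodide lithium alkoxide 12 (not isolated), via allylchromium(III) species 13 (not isolated), via macrocyclic dihydroxy ester 14 (not isolated)
Conditions: CrCl2 (6 equiv), LiI (1.5 equiv), THF, 2 mM (syringe pump), rt; H2O; PPTS (cat.), CH2Cl2, rt
Reagents that add atoms: none
Why: Nozaki–Hiyama–Kishi-type allylation in its CrCl2/LiI vinyl-epoxide variant, run as a macrocyclisation: iodide opens the acrylate-activated epoxide SN2′, Cr(II) gives an allylchromium whose C8 substituent is an alkoxide (not a leaving group, so no 1,4-elimination), and γ-attack of C7 on the enal through a chair transition state gives the anti C6/C7 pair (trans-lactone) on the face fixed by C8 and the Z-enyne tether; O6 then lactonises, while the 8β-OH is badly placed to reach C12.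

Step 9
Reactants: 15 (4Z,6R,7R,8R,10R)-8-hydroxy-1,10-bis(triethylsilyloxy)germacra-4,11(13)-dien-2-yn-12,6-olide (C1 epimers); 16 (S)-2-methylbutanoic acid
Product: 18 (4Z,6R,7R,8R,10R)-8-[(2S)-2-methylbutanoyloxy]-1,10-bis(triethylsilyloxy)germacra-4,11(13)-dien-2-yn-12,6-olide (C1 epimers), via O-acylisourea 17 (not isolated)
Conditions: 16, DCC, DMAP (cat.), CH2Cl2, 0 °C → rt
Reagents that add atoms: none
Why: Steglich esterification of the only free hydroxyl; C8 keeps its configuration because the C8–O bond is not broken, and the carbodiimide route avoids a ketene, so the (S) centre of the acid is retained.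

Step 10
Reactants: 18 (4Z,6R,7R,8R,10R)-8-[(2S)-2-methylbutanoyloxy]-1,10-bis(triethylsilyloxy)germacra-4,11(13)-dien-2-yn-12,6-olide (C1 epimers)
Product: 22 CNP0174601.1 (4Z,6R,7R,8R,10R)-8-[(2S)-2-methylbutanoyloxy]-1-oxo-3,10-epoxygermacra-2,4,11(13)-trien-12,6-olide, via C1 carbinol 19 (not isolated), via silyloxy ynone 20 (not isolated), via hydroxy ynone 21 (not isolated)
Conditions: 4-acetamido-2,2,6,6-tetramethyl-1-oxopiperidinium tetrafluoroborate (1.2 equiv), Bi(OTf)3 (5 mol %), MeCN/H2O 50:1, 0 °C → rt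
Reagents that add atoms: none
Why: Proposed new method: a self-ordered oxidative desilylation/transannular oxa-Michael cascade. The Lewis acid in wet MeCN hydrolyses the secondary propargylic TES ether far faster than the tertiary neopentyl one, and the oxoammonium cation oxidises the freed C1 carbinol by hydride abstraction before a vicinal diol can form (so no glycol cleavage, and both C1 epimers converge). The acid released by that oxidation then removes the tertiary TES group, and O10 adds 5-endo-dig to C3 of the strained, acid-activated ynone, forming the O–C3 bond and the furanone with C10 retained. The closest known reaction types are Lewis-acid/nitroxyl oxidative deprotection of silyl ethers to carbonyl compounds and acid- or gold-catalysed cycloisomerisation of α′-hydroxy ynones to 3(2H)-furanones.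

## Compound list
1 | (R)-(−)-linalool, (3R)-3,7-dimethylocta-1,6-dien-3-ol | C=C[C@](C)(O)CCC=C(C)C | starting material
2 | (3R)-3,7-dimethyl-3-(triethylsilyloxy)octa-1,6-diene | C=C[C@](C)(O[Si](CC)(CC)CC)CCC=C(C)C | intermediate
3 | (2R)-2-methyl-2-(triethylsilyloxy)pentanedial | O=C[C@](C)(O[Si](CC)(CC)CC)CCC=O | intermediate
4 | (2R,4S)-4-chloro-2-methyl-2-(triethylsilyloxy)pentanedial | O=C[C@](C)(O[Si](CC)(CC)CC)C[C@H](Cl)C=O | intermediate
5 | methyl (3R,4S,6R)-4-chloro-3-hydroxy-6-methyl-2-methylidene-7-oxo-6-(triethylsilyloxy)heptanoate (anti-chlorohydrin) | C=C(C(=O)OC)[C@@H](O)[C@@H](Cl)C[C@@](C)(O[Si](CC)(CC)CC)C=O | intermediate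
6 | methyl 2-[(2R,3R)-3-[(2R)-2-methyl-3-oxo-2-(triethylsilyloxy)propyl]oxiran-2-yl]prop-2-enoate (trans-epoxide) | C=C(C(=O)OC)[C@H]1O[C@@H]1C[C@@](C)(O[Si](CC)(CC)CC)C=O | intermediate
7 | (Z)-3-methylpent-2-en-4-yn-1-ol | C#C/C(C)=C\CO | starting material
8 | dilithiated enynol (O-lithio, C5-lithio derivative of 7) | [Li]C#C/C(C)=C\CO[Li] | intermediate
9 | dilithium dialkoxide adduct of 8 and 6 (C1 epimers) | C=C(C(=O)OC)[C@H]1O[C@@H]1C[C@@](C)(O[Si](CC)(CC)CC)C(O[Li])C#C/C(C)=C\CO[Li] | intermediate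
10 | methyl 2-[(2R,3R)-3-[(2R,6Z)-2,6-dimethyl-2,3,8-tris(triethylsilyloxy)oct-6-en-4-yn-1-yl]oxiran-2-yl]prop-2-enoate (C1 epimers) | C=C(C(=O)OC)[C@H]1O[C@@H]1C[C@@](C)(O[Si](CC)(CC)CC)C(O[Si](CC)(CC)CC)C#C/C(C)=C\CO[Si](CC)(CC)CC | intermediate
11 | methyl 2-[(2R,3R)-3-[(2R,6Z)-2,6-dimethyl-8-oxo-2,3-bis(triethylsilyloxy)oct-6-en-4-yn-1-yl]oxiran-2-yl]prop-2-enoate (C1 epimers) | C=C(C(=O)OC)[C@H]1O[C@@H]1C[C@@](C)(O[Si](CC)(CC)CC)C(O[Si](CC)(CC)CC)C#C/C(C)=C\C=O | intermediate
12 | lithium alkoxide of methyl (4R,6R,10Z)-4-hydroxy-2-(iodomethyl)-6,10-dimethyl-12-oxo-6,7-bis(triethylsilyloxy)dodeca-2,10-dien-8-ynoate (2E/Z) | O=C/C=C(C)\C#CC(O[Si](CC)(CC)CC)[C@](C)(O[Si](CC)(CC)CC)C[C@@H](O[Li])C=C(CI)C(=O)OC | intermediate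
13 | allylchromium(III) species, CH2I of 12 replaced by CH2CrCl2 | O=C/C=C(C)\C#CC(O[Si](CC)(CC)CC)[C@](C)(O[Si](CC)(CC)CC)C[C@@H](O[Li])C=C(C[Cr](Cl)Cl)C(=O)OC | intermediate
14 | methyl (4Z,6R,7R,8R,10R)-6,8-dihydroxy-1,10-bis(triethylsilyloxy)germacra-4,11(13)-dien-2-yn-12-oate (C1 epimers) | CC[Si](CC)(CC)OC1C#C/C(C)=C\[C@@H](O)[C@H](C(=C)C(=O)OC)[C@H](O)C[C@@]1(C)O[Si](CC)(CC)CC | intermediate
15 | (4Z,6R,7R,8R,10R)-8-hydroxy-1,10-bis(triethylsilyloxy)germacra-4,11(13)-dien-2-yn-12,6-olide (C1 epimers) | C=C1C(=O)O[C@@H]2/C=C(/C)C#CC(O[Si](CC)(CC)CC)[C@](C)(O[Si](CC)(CC)CC)C[C@@H](O)[C@@H]12 | intermediate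
16 | (S)-2-methylbutanoic acid | CC[C@H](C)C(=O)O | starting material
17 | O-[(2S)-2-methylbutanoyl]-N,N'-dicyclohexylisourea | CC[C@H](C)C(=O)OC(=NC1CCCCC1)NC1CCCCC1 | intermediate
18 | (4Z,6R,7R,8R,10R)-8-[(2S)-2-methylbutanoyloxy]-1,10-bis(triethylsilyloxy)germacra-4,11(13)-dien-2-yn-12,6-olide (C1 epimers) | C=C1C(=O)O[C@@H]2/C=C(/C)C#CC(O[Si](CC)(CC)CC)[C@](C)(O[Si](CC)(CC)CC)C[C@@H](OC(=O)[C@@H](C)CC)[C@@H]12 | intermediate
19 | C1 carbinol: 1-hydroxy-10-(triethylsilyloxy) analogue of 18 (C1 epimers) | C=C1C(=O)O[C@@H]2/C=C(/C)C#CC(O)[C@](C)(O[Si](CC)(CC)CC)C[C@@H](OC(=O)[C@@H](C)CC)[C@@H]12 | intermediate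
20 | silyloxy ynone: (4Z,6R,7R,8R,10R)-8-[(2S)-2-methylbutanoyloxy]-1-oxo-10-(triethylsilyloxy)germacra-4,11(13)-dien-2-yn-12,6-olide | C=C1C(=O)O[C@@H]2/C=C(/C)C#CC(=O)[C@](C)(O[Si](CC)(CC)CC)C[C@@H](OC(=O)[C@@H](C)CC)[C@@H]12 | intermediate
21 | hydroxy ynone: (4Z,6R,7R,8R,10R)-10-hydroxy-8-[(2S)-2-methylbutanoyloxy]-1-oxogermacra-4,11(13)-dien-2-yn-12,6-olide | C=C1C(=O)O[C@@H]2/C=C(/C)C#CC(=O)[C@](C)(O)C[C@@H](OC(=O)[C@@H](C)CC)[C@@H]12 | intermediate
22 | CNP0174601.1, (4Z,6R,7R,8R,10R)-8-[(2S)-2-methylbutanoyloxy]-1-oxo-3,10-epoxygermacra-2,4,11(13)-trien-12,6-olide | C=C1C(=O)O[C@@H]2/C=C(/C)C3=CC(=O)[C@@](C)(C[C@@H](OC(=O)[C@@H](C)CC)[C@@H]12)O3 | target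

## Step count
Total steps: 10. Longest linear sequence: 10 (1 → 22). Compounds 7 and 16 enter as purchased.

## Steps most likely to fail

**Step 8 (ring closure).**
- The CrCl2/LiI opening of vinyl epoxides is established for intermolecular additions; its use to close a strained 10-membered enyne ring is an extension.
- It may give oligomers, the wrong C6/C7 face, or E-enal.
- The fallback sets out from 11 and comes back at 15.
  - MgBr2·OEt2 opens the epoxide SN2′ to methyl (2Z,4R,6R,10Z)-2-(bromomethyl)-4-hydroxy-6,10-dimethyl-12-oxo-6,7-bis(triethylsilyloxy)dodeca-2,10-dien-8-ynoate F5.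
  - TMSCl/imidazole converts it to its C8 trimethylsilyl ether F6.
  - A classical Barbier/NHK closure of this pre-formed allylic bromide (CrCl2, THF/DMF, high dilution) gives the macrocyclic 8-trimethylsilyloxy hydroxy ester F7. Here a non-chelating silyl ether, not a chromium alkoxide, steers the face, which is the best-tested closure for germacranolide rings.
  - Citric acid in MeOH at 0 °C removes only the TMS ether and lactonises to 15.

**Step 10 (the new cascade).**
- Oxidation of the hindered propargylic carbinol may be slow.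
- The tertiary TES ether may leave too early.
- The oxoammonium salt may attack the enyne.
- The fallback uses only known reactions, sets out from 18 and comes back at 22.
  - HF·pyridine in MeCN removes both TES groups to give (4Z,6R,7R,8R,10R)-1,10-dihydroxy-8-[(2S)-2-methylbutanoyloxy]germacra-4,11(13)-dien-2-yn-12,6-olide F8.
  - Dess–Martin periodinane oxidises its only secondary alcohol to the hydroxy ynone 21, which is now isolated.
  - A cationic gold(I) catalyst ((Ph3P)AuNTf2, 5 mol %, toluene, rt) closes 21 by 5-endo-dig hydroalkoxylation to 22.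

**Step 4 (selective addition to a labile α-chloro dialdehyde).**
- The vinylalane may also touch the C1 aldehyde.
- The free C1 aldehyde may interfere in the closure of step 5.
- The fallback differentiates the two termini in time instead of by reactivity. It sets out from 2, comes back at 6, and is one step longer.
  - One equivalent of ozone (pyridine, indicator end point) cleaves only the trisubstituted alkene to (4R)-4-methyl-4-(triethylsilyloxy)hex-5-enal F1.
  - The same α-chlorination gives (2S,4R)-2-chloro-4-methyl-4-(triethylsilyloxy)hex-5-enal F2.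
  - Vinylalane addition gives methyl (3R,4S,6R)-4-chloro-3-hydroxy-6-methyl-2-methylidene-6-(triethylsilyloxy)oct-7-enoate F3.
  - Cs2CO3 closes it to methyl 2-[(2R,3R)-3-[(2R)-2-methyl-2-(triethylsilyloxy)but-3-en-1-yl]oxiran-2-yl]prop-2-enoate F4.
  - A second ozonolysis, selective for the vinyl group over the electron-poor acrylate, gives 6.

## Further compounds
F1 | step 4 | (4R)-4-methyl-4-(triethylsilyloxy)hex-5-enal | C=C[C@](C)(O[Si](CC)(CC)CC)CCC=O
F2 | step 4 | (2S,4R)-2-chloro-4-methyl-4-(triethylsilyloxy)hex-5-enal | C=C[C@](C)(O[Si](CC)(CC)CC)C[C@H](Cl)C=O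
F3 | step 4 | methyl (3R,4S,6R)-4-chloro-3-hydroxy-6-methyl-2-methylidene-6-(triethylsilyloxy)oct-7-enoate | C=C(C(=O)OC)[C@@H](O)[C@@H](Cl)C[C@@](C)(O[Si](CC)(CC)CC)C=C
F4 | step 4 | methyl 2-[(2R,3R)-3-[(2R)-2-methyl-2-(triethylsilyloxy)but-3-en-1-yl]oxiran-2-yl]prop-2-enoate | C=C(C(=O)OC)[C@H]1O[C@@H]1C[C@@](C)(O[Si](CC)(CC)CC)C=C
F5 | step 8 | methyl (2Z,4R,6R,10Z)-2-(bromomethyl)-4-hydroxy-6,10-dimethyl-12-oxo-6,7-bis(triethylsilyloxy)dodeca-2,10-dien-8-ynoate (C7 epimers) | O=C/C=C(C)\C#CC(O[Si](CC)(CC)CC)[C@](C)(O[Si](CC)(CC)CC)C[C@@H](O)/C=C(\CBr)C(=O)OC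
F6 | step 8 | C8 (chain C4) trimethylsilyl ether of F5 | O=C/C=C(C)\C#CC(O[Si](CC)(CC)CC)[C@](C)(O[Si](CC)(CC)CC)C[C@@H](O[Si](C)(C)C)/C=C(\CBr)C(=O)OC
F7 | step 8 | methyl (4Z,6R,7S,8R,10R)-6-hydroxy-1,10-bis(triethylsilyloxy)-8-(trimethylsilyloxy)germacra-4,11(13)-dien-2-yn-12-oate (C1 epimers) | CC[Si](CC)(CC)OC1C#C/C(C)=C\[C@@H](O)[C@H](C(=C)C(=O)OC)[C@H](O[Si](C)(C)C)C[C@@]1(C)O[Si](CC)(CC)CC
F8 | step 10 | (4Z,6R,7R,8R,10R)-1,10-dihydroxy-8-[(2S)-2-methylbutanoyloxy]germacra-4,11(13)-dien-2-yn-12,6-olide (C1 epimers) | C=C1C(=O)O[C@@H]2/C=C(/C)C#CC(O)[C@](C)(O)C[C@@H](OC(=O)[C@@H](C)CC)[C@@H]12
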